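**Retrosynthetic overview**
- Target 16 comes from its tri-O-benzyl ether 15 by hydrogenolysis. The pyranone ring C is the last ring formed, by acid closure of the β-keto acetal 13.
- 13 comes from the 2'-hydroxychalcone 11 by an oxidative 1,2-aryl shift (trivalent thallium) that moves the chroman aryl group from Cβ to Cα.
- 11 is made by the key C–C bond formation: an intermolecular Claisen–Schmidt aldol condensation of acetophenone 9 (ring A) with aldehyde 7 (ring B/chroman fragment).
- 7 carries the first ring formed, the dihydropyran ring of the chroman, closed by acid cyclisation of the o-prenylphenol 6. 6 comes from 3,4-dihydroxybenzaldehyde 1 by O-allylation, aromatic Claisen rearrangement and cross-metathesis.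
- 9 comes from 2,4,6-trihydroxyacetophenone 8 by double O-benzylation.

Assumption: the target SMILES contains no stereocentre (the compound is achiral), so it is made as drawn and no asymmetric step is needed. The only stereo-element on the route is the E double bond of chalcone 11.

**Step 1**
Reactants: 1 3,4-dihydroxybenzaldehyde
Product: 2 4-(allyloxy)-3-hydroxybenzaldehyde
Conditions: allyl bromide (1.5 equiv), NaHCO3 (1.5 equiv), NaI (0.3 equiv), DMF, 40 °C, 20 h
Reagents that add atoms: allyl bromide (C=CCBr)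
Why: The 4-OH para to the formyl group is the more acidic phenol, so the weak base ionises only it and Williamson O-alkylation gives the 4-allyl ether regioselectively; no stereocentre is formed.

**Step 2**
Reactants: 2 4-(allyloxy)-3-hydroxybenzaldehyde
Product: 3 4-(allyloxy)-3-(benzyloxy)benzaldehyde
Conditions: BnBr (1.2 equiv), K2CO3 (1.5 equiv), DMF, rt, 6 h
Reagents that add atoms: benzyl bromide (BrCc1ccccc1)
Why: Williamson ether synthesis on the only remaining phenol installs a benzyl ether that survives heat, acid, base and the thallium oxidation and is removed last.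

**Step 3**
Reactants: 3 4-(allyloxy)-3-(benzyloxy)benzaldehyde
Product: 5 3-allyl-5-(benzyloxy)-4-hydroxybenzaldehyde, via ortho-dienone 4 (not isolated)
Conditions: N,N-diethylaniline, 195 °C, argon, 5 h
Reagents that add atoms: none
Why: The aromatic Claisen rearrangement ([3,3]-sigmatropic shift) can deliver the allyl group only to C5, the single free ortho position, and dienone 4 tautomerises to the phenol.

**Step 4**
Reactants: 5 3-allyl-5-(benzyloxy)-4-hydroxybenzaldehyde
Product: 6 3-(benzyloxy)-4-hydroxy-5-(3-methylbut-2-en-1-yl)benzaldehyde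
Conditions: 2-methyl-2-butene (large excess, co-solvent), second-generation Grubbs catalyst (H2IMes)(PCy3)Cl2Ru=CHPh (5 mol %), CH2Cl2, 40 °C (sealed), 12 h
Reagents that add atoms: 2-methyl-2-butene (CC=C(C)C)
Why: Olefin cross-metathesis of the terminal allyl group with excess 2-methyl-2-butene gives the prenyl group with loss of propene; the trisubstituted product is inert to further metathesis and has no E/Z issue.

**Step 5**
Reactants: 6 3-(benzyloxy)-4-hydroxy-5-(3-methylbut-2-en-1-yl)benzaldehyde
Product: 7 8-(benzyloxy)-2,2-dimethylchroman-6-carbaldehyde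
Conditions: Amberlyst 15 (sulfonic acid resin), toluene, 80 °C, 4 h
Reagents that add atoms: none
Why: In this acid-catalysed hydroalkoxylation, Markovnikov protonation of the prenyl olefin gives a tertiary cation that the adjacent phenol captures in a six-membered ring closure; the quaternary carbon carries two methyl groups and is not a stereocentre.

**Step 6**
Reactants: 8 1-(2,4,6-trihydroxyphenyl)ethan-1-one
Product: 9 1-[2,4-bis(benzyloxy)-6-hydroxyphenyl]ethan-1-one
Conditions: BnBr (2.1 equiv), K2CO3 (2.2 equiv), DMF, 0 °C to rt, 12 h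
Reagents that add atoms: benzyl bromide (BrCc1ccccc1)
Why: Williamson etherification stops at the dibenzyl ether because the last ortho OH is hydrogen-bonded to the ketone and far less nucleophilic.

**Step 7**
Reactants: 9 1-[2,4-bis(benzyloxy)-6-hydroxyphenyl]ethan-1-one; 7 8-(benzyloxy)-2,2-dimethylchroman-6-carbaldehyde
Product: 11 (E)-1-[2,4-bis(benzyloxy)-6-hydroxyphenyl]-3-[8-(benzyloxy)-2,2-dimethylchroman-6-yl]prop-2-en-1-one, via aldol adduct 10 (not isolated)
Conditions: KOH (50% aq., 10 equiv), EtOH/THF (1:1), rt, 48 h; then dilute HCl to pH 4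
Reagents that add atoms: none
Why: In this Claisen–Schmidt crossed aldol condensation the aldehyde is non-enolisable and the methyl ketone is the only enolate source, so a single C–C bond forms and E1cB dehydration gives the conjugated enone with the thermodynamically favoured E geometry.

**Step 8**
Reactants: 11 (E)-1-[2,4-bis(benzyloxy)-6-hydroxyphenyl]-3-[8-(benzyloxy)-2,2-dimethylchroman-6-yl]prop-2-en-1-one
Product: 13 1-[2,4-bis(benzyloxy)-6-hydroxyphenyl]-2-[8-(benzyloxy)-2,2-dimethylchroman-6-yl]-3,3-dimethoxypropan-1-one (racemic), via methoxythallation adduct 12 (not isolated)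
Conditions: Tl(NO3)3·3H2O (1.2 equiv), MeOH/HC(OMe)3/CH2Cl2 (3:1:1), rt, 4 h
Reagents that add atoms: methanol (CO)
Why: In this oxidative rearrangement, methoxythallation of the enone is followed by a 1,2-shift of the electron-rich 4-alkoxyaryl group from Cβ to Cα with loss of monovalent thallium and capture of the oxocarbenium ion by methanol; the new sp3 centre is racemic and is erased in step 9.

**Step 9**
Reactants: 13 1-[2,4-bis(benzyloxy)-6-hydroxyphenyl]-2-[8-(benzyloxy)-2,2-dimethylchroman-6-yl]-3,3-dimethoxypropan-1-one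
Product: 15 5,7-bis(benzyloxy)-3-[8-(benzyloxy)-2,2-dimethylchroman-6-yl]-4H-chromen-4-one, via 2-methoxyisoflavanone 14 (not isolated)
Conditions: 10% aq. HCl, MeOH/THF (2:1), 60 °C, 3 h
Reagents that add atoms: none
Why: Acid-catalysed transacetalisation by the ortho phenol closes ring C and β-elimination of methanol gives the conjugated 4-pyranone (isoflavone); benzyl ethers and the chroman ether are stable to dilute HCl.

**Step 10**
Reactants: 15 5,7-bis(benzyloxy)-3-[8-(benzyloxy)-2,2-dimethylchroman-6-yl]-4H-chromen-4-one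
Product: 16 5,7-dihydroxy-3-(8-hydroxy-2,2-dimethylchroman-6-yl)-4H-chromen-4-one
Conditions: H2 (1 atm), 10% Pd/C, THF/MeOH (1:1), rt, monitored and stopped at full debenzylation
Reagents that add atoms: none
Why: Catalytic hydrogenolysis cleaves the three benzyl aryl ethers as toluene, while the non-benzylic chroman C–O bond is untouched and the vinylogous-ester C2=C3 bond reduces only slowly at 1 atm.

**Compound list**
1 | 3,4-dihydroxybenzaldehyde | O=Cc1ccc(O)c(O)c1 | starting material
2 | 4-(allyloxy)-3-hydroxybenzaldehyde | O=Cc1ccc(OCC=C)c(O)c1 | intermediate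
3 | 4-(allyloxy)-3-(benzyloxy)benzaldehyde | O=Cc1ccc(OCC=C)c(OCc2ccccc2)c1 | intermediate
4 | 6-allyl-2-(benzyloxy)-4-formylcyclohexa-2,4-dien-1-one (racemic ortho-dienone, not isolated) | O=CC1=CC(CC=C)C(=O)C(OCc2ccccc2)=C1 | intermediate
5 | 3-allyl-5-(benzyloxy)-4-hydroxybenzaldehyde | O=Cc1cc(CC=C)c(O)c(OCc2ccccc2)c1 | intermediate
6 | 3-(benzyloxy)-4-hydroxy-5-(3-methylbut-2-en-1-yl)benzaldehyde | O=Cc1cc(CC=C(C)C)c(O)c(OCc2ccccc2)c1 | intermediate
7 | 8-(benzyloxy)-2,2-dimethylchroman-6-carbaldehyde | CC1(C)CCc2cc(C=O)cc(OCc3ccccc3)c2O1 | intermediate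
8 | 1-(2,4,6-trihydroxyphenyl)ethan-1-one | CC(=O)c1c(O)cc(O)cc1O | starting material
9 | 1-[2,4-bis(benzyloxy)-6-hydroxyphenyl]ethan-1-one | CC(=O)c1c(O)cc(OCc2ccccc2)cc1OCc1ccccc1 | intermediate
10 | 1-[2,4-bis(benzyloxy)-6-hydroxyphenyl]-3-[8-(benzyloxy)-2,2-dimethylchroman-6-yl]-3-hydroxypropan-1-one (racemic aldol adduct, not isolated) | CC1(C)CCc2cc(C(O)CC(=O)c3c(O)cc(OCc4ccccc4)cc3OCc3ccccc3)cc(OCc3ccccc3)c2O1 | intermediate
11 | (E)-1-[2,4-bis(benzyloxy)-6-hydroxyphenyl]-3-[8-(benzyloxy)-2,2-dimethylchroman-6-yl]prop-2-en-1-one | CC1(C)CCc2cc(/C=C/C(=O)c3c(O)cc(OCc4ccccc4)cc3OCc3ccccc3)cc(OCc3ccccc3)c2O1 | intermediate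
12 | 1-[2,4-bis(benzyloxy)-6-hydroxyphenyl]-3-[8-(benzyloxy)-2,2-dimethylchroman-6-yl]-2-(dinitratothallio)-3-methoxypropan-1-one (methoxythallation adduct, not isolated) | CC1(C)CCc2cc(C(OC)C([Tl](O[N+](=O)[O-])O[N+](=O)[O-])C(=O)c3c(O)cc(OCc4ccccc4)cc3OCc3ccccc3)cc(OCc3ccccc3)c2O1 | intermediate
13 | 1-[2,4-bis(benzyloxy)-6-hydroxyphenyl]-2-[8-(benzyloxy)-2,2-dimethylchroman-6-yl]-3,3-dimethoxypropan-1-one (racemic) | CC1(C)CCc2cc(C(C(OC)OC)C(=O)c3c(O)cc(OCc4ccccc4)cc3OCc3ccccc3)cc(OCc3ccccc3)c2O1 | intermediate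
14 | 5,7-bis(benzyloxy)-3-[8-(benzyloxy)-2,2-dimethylchroman-6-yl]-2-methoxychroman-4-one (2-methoxyisoflavanone, not isolated) | COC1Oc2cc(OCc3ccccc3)cc(OCc3ccccc3)c2C(=O)C1c1cc2c(c(OCc3ccccc3)c1)OC(C)(C)CC2 | intermediate
15 | 5,7-bis(benzyloxy)-3-[8-(benzyloxy)-2,2-dimethylchroman-6-yl]-4H-chromen-4-one | CC1(C)CCc2cc(-c3coc4cc(OCc5ccccc5)cc(OCc5ccccc5)c4c3=O)cc(OCc3ccccc3)c2O1 | intermediate
16 | 5,7-dihydroxy-3-(8-hydroxy-2,2-dimethylchroman-6-yl)-4H-chromen-4-one | CC1(C)CCc2cc(-c3coc4cc(O)cc(O)c4c3=O)cc(O)c2O1 | target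

**Step count and risks**
Total steps: 10. Longest linear sequence: 9 steps (steps 1, 2, 3, 4, 5, 7, 8, 9, 10 from compound 1); step 6 is a one-step side branch.

**Step 4 (cross-metathesis on the free, fairly acidic phenol 5).** The catalyst may be deactivated or the allyl group may isomerise to propenyl. The fallback builds the chroman without metathesis; it sets out from 3 and comes back at 7.
- The allyl ether of 3 is cleaved with Pd(PPh3)4 (2 mol %) and morpholine in THF at rt to give 3-(benzyloxy)-4-hydroxybenzaldehyde F1.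
- This phenol is alkylated with 3-chloro-3-methylbut-1-yne (DBU, CuCl2 cat., MeCN, 0 °C to rt) to the tertiary propargyl ether 3-(benzyloxy)-4-[(2-methylbut-3-yn-2-yl)oxy]benzaldehyde F2.
- Heating F2 in N,N-diethylaniline at 190 °C triggers propargyl Claisen rearrangement, 1,5-hydrogen shift and 6π-electrocyclisation onto the only free ortho carbon, giving 8-(benzyloxy)-2,2-dimethyl-2H-chromene-6-carbaldehyde F3.
- Chemoselective hydrogenation of the chromene double bond (H2 1 atm, Pd/C poisoned with Ph2S, EtOAc, rt) leaves the benzyl ether and aldehyde intact and gives 7.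

**Step 7 (Claisen–Schmidt condensation).** The phenoxide of 9 lowers the acidity of the methyl ketone and the aldehyde 7 is electron-rich, so conversion may be slow or flavanone may form. The fallback masks the chelated phenol before the aldol; it sets out from 9 and comes back at 11.
- 9 is treated with NaH and MOMCl in DMF at 0 °C to give 1-[2,4-bis(benzyloxy)-6-(methoxymethoxy)phenyl]ethan-1-one F4.
- F4 enolises cleanly and condenses with 7 (KOH, EtOH/THF, rt) to (E)-1-[2,4-bis(benzyloxy)-6-(methoxymethoxy)phenyl]-3-[8-(benzyloxy)-2,2-dimethylchroman-6-yl]prop-2-en-1-one F5.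
- Brief treatment of F5 with HCl in MeOH/THF at 40 °C removes the MOM group and gives 11.

**Step 8 (thallium-mediated oxidative rearrangement).** Aurone formation, over-oxidation of the electron-rich rings or a low yield are possible. The fallback performs the aryl shift on the flavanone with hypervalent iodine; it sets out from 11 and comes back at 15, bypassing 13 and step 9.
- 11 is isomerised with NaOAc in refluxing EtOH (intramolecular oxa-Michael addition) to racemic 5,7-bis(benzyloxy)-2-[8-(benzyloxy)-2,2-dimethylchroman-6-yl]chroman-4-one F6.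
- F6 is treated with PhI(OAc)2 and catalytic H2SO4 in HC(OMe)3 at rt. Iodination of the enol ether, migration of the electron-rich aryl group from C2 to C3 and loss of a proton give isoflavone 15 directly.

**Further compounds**
F1 | step 4 | 3-(benzyloxy)-4-hydroxybenzaldehyde | O=Cc1ccc(O)c(OCc2ccccc2)c1
F2 | step 4 | 3-(benzyloxy)-4-[(2-methylbut-3-yn-2-yl)oxy]benzaldehyde | O=Cc1ccc(OC(C)(C)C#C)c(OCc2ccccc2)c1
F3 | step 4 | 8-(benzyloxy)-2,2-dimethyl-2H-chromene-6-carbaldehyde | CC1(C)C=Cc2cc(C=O)cc(OCc3ccccc3)c2O1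
F4 | step 7 | 1-[2,4-bis(benzyloxy)-6-(methoxymethoxy)phenyl]ethan-1-one | COCOc1cc(OCc2ccccc2)cc(OCc2ccccc2)c1C(C)=O
F5 | step 7 | (E)-1-[2,4-bis(benzyloxy)-6-(methoxymethoxy)phenyl]-3-[8-(benzyloxy)-2,2-dimethylchroman-6-yl]prop-2-en-1-one | CC1(C)CCc2cc(/C=C/C(=O)c3c(OCOC)cc(OCc4ccccc4)cc3OCc3ccccc3)cc(OCc3ccccc3)c2O1
F6 | step 8 | 5,7-bis(benzyloxy)-2-[8-(benzyloxy)-2,2-dimethylchroman-6-yl]chroman-4-one (racemic) | CC1(C)CCc2cc(C3CC(=O)c4c(OCc5ccccc5)cc(OCc5ccccc5)cc4O3)cc(OCc3ccccc3)c2O1
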